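**Strategy.** Ring A (five-membered, C1–C5; C1 = methyl-bearing fusion carbon, C5 = fusion CH) and ring B (seven-membered, C1, C5–C10) are made together from a cyclohexene. A cationic gold catalyst triggers 6-endo attack of an isopropenyl CH2 (C2) on a terminal alkyne carbon (C3); the tertiary cation at C1, next to the silyloxy carbon C10, is quenched by a 1,2-shift of ring carbon C5 from C10 to C1. One operation thus closes ring A, enlarges the six-membered ring to ring B and sets quaternary C1; it exploits that C1 is bonded to C2, C5 and C10 at once. The precursor is a 1-isopropenyl-2-ethynylcyclohex-2-enyl silyl ether made from p-benzoquinone monoketal.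

Key step: step 7

Numbering: C1 (quaternary, angular CH3), C2, C3 (CH2), C4 (OH, isopropyl), C5 (fusion CH), C6 (acyloxy), C7 (C=O), C8 (C–CH3), C9 (CH–OH), C10 (CH2); the same numbers are used for the matching carbons of the monocyclic precursors ("future C…"), whose names carry spiro locants.

Assumption: the organocerium reagent in step 4 attacks anti to the ring methyl. If the intrinsic preference were the reverse, the antipodal ligand in step 1 would give the same configuration at future C10, because C8 is erased in step 13.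

**Step 1**
Reactants: 1 1,4-dioxaspiro[4.5]deca-6,9-dien-8-one
Product: 2 (S)-10-methyl-1,4-dioxaspiro[4.5]dec-6-en-8-one
Conditions: Me2Zn, Cu(OTf)2 (2 mol%), BINOL-derived phosphoramidite with a bis(1-phenylethyl)amino group (4 mol%, antipode that gives the S product), toluene, −25 °C; aq NH4Cl
Reagents that add atoms: dimethylzinc, C[Zn]C
Why: Copper-catalysed enantioselective conjugate addition of a dialkylzinc, in which the chiral copper complex selects the enone face and sets future C8, and the zinc dienolate formed is no longer an acceptor, so only one methyl adds.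

**Step 2**
Reactants: 2 (S)-10-methyl-1,4-dioxaspiro[4.5]dec-6-en-8-one
Product: 3 (S)-7-iodo-10-methyl-1,4-dioxaspiro[4.5]dec-6-en-8-one
Conditions: I2, pyridine, CH2Cl2, 0 °C to rt
Reagents that add atoms: iodine, II
Why: α-Iodination of an enone (pyridine conjugate addition, iodination, elimination; Baylis–Hillman-type pathway) places iodine only on the α-carbon of the remaining enone, future C5.

**Step 3**
Reactants: 3 (S)-7-iodo-10-methyl-1,4-dioxaspiro[4.5]dec-6-en-8-one
Product: 4 (S)-10-methyl-7-[(trimethylsilyl)ethynyl]-1,4-dioxaspiro[4.5]dec-6-en-8-one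
Conditions: ethynyltrimethylsilane, PdCl2(PPh3)2 (5 mol%), copper iodide CuI (10 mol%), iPr2NH, THF, 0 °C to rt
Reagents that add atoms: ethynyltrimethylsilane, C#C[Si](C)(C)C
Why: Sonogashira coupling of the reactive α-iodoenone installs future C4 and C3 without touching the ketal or the stereocentre.

**Step 4**
Reactants: 4 (S)-10-methyl-7-[(trimethylsilyl)ethynyl]-1,4-dioxaspiro[4.5]dec-6-en-8-one
Product: 5 (8S,10S)-10-methyl-8-(prop-1-en-2-yl)-7-[(trimethylsilyl)ethynyl]-1,4-dioxaspiro[4.5]dec-6-en-8-ol (OH cis to the ring methyl)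
Conditions: CH2=C(CH3)MgBr, CeCl3, THF, −78 °C; aq NH4Cl
Reagents that add atoms: isopropenylmagnesium bromide, C=C(C)[Mg]Br
Why: 1,2-Addition of a weakly basic organocerium reagent to the enone carbonyl, with attack anti to the ring methyl expected to set the tertiary carbinol (future C10) with OH cis to that methyl.

**Step 5**
Reactants: 5 (8S,10S)-10-methyl-8-(prop-1-en-2-yl)-7-[(trimethylsilyl)ethynyl]-1,4-dioxaspiro[4.5]dec-6-en-8-ol
Product: 6 (8S,10S)-7-ethynyl-10-methyl-8-(prop-1-en-2-yl)-1,4-dioxaspiro[4.5]dec-6-en-8-ol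
Conditions: K2CO3 (cat.), MeOH, rt
Reagents that add atoms: none
Why: Base-catalysed methanolysis of the alkynyl C–Si bond frees the terminal alkyne needed for 6-endo attack and leaves the tertiary alcohol untouched.

**Step 6**
Reactants: 6 (8S,10S)-7-ethynyl-10-methyl-8-(prop-1-en-2-yl)-1,4-dioxaspiro[4.5]dec-6-en-8-ol
Product: 7 triethyl{[(8S,10S)-7-ethynyl-10-methyl-8-(prop-1-en-2-yl)-1,4-dioxaspiro[4.5]dec-6-en-8-yl]oxy}silane
Conditions: Et3SiOTf, 2,6-lutidine, CH2Cl2, −78 °C
Reagents that add atoms: triethylsilyl trifluoromethanesulfonate, CC[Si](CC)(CC)OS(=O)(=O)C(F)(F)F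
Why: Silylation of the hindered tertiary alcohol with a silyl triflate and a hindered base gives the silyl ether whose oxygen later drives the pinacol shift.

**Step 7**
Reactants: 7 triethyl{[(8S,10S)-7-ethynyl-10-methyl-8-(prop-1-en-2-yl)-1,4-dioxaspiro[4.5]dec-6-en-8-yl]oxy}silane
Product: 8 (1S,8S)-bicyclic dienone ketal: ring A cyclopentene (C3=C4), C5=C6, C7 ethylene ketal, 8-CH3, C10 ketone, angular 1-CH3
Conditions: Ph3PAuNTf2 (5 mol%), iPrOH (1.1 equiv), CH2Cl2, 0 °C to rt
Reagents that add atoms: none
Why: The cationic gold catalyst activates the terminal alkyne, the isopropenyl CH2 (C2) attacks C3 in a 6-endo-dig carbocyclisation, and the tertiary cation at C1 is trapped by 1,2-migration of the alkenyl carbon C5 from the silyloxy carbon C10, after which isopropanol takes the silyl group and protodeauration at C4 releases the catalyst. This is the gold-catalysed carbocyclisation/pinacol cascade of 3-silyloxy-1,5-enynes, a pinacol-terminated Prins-type cyclisation. Ring A is closed by the 6-endo-dig attack (C2–C3) followed by contraction of the transient six-membered cation through the 1,2-shift (C1–C5), and the same shift enlarges the cyclohexene to ring B. The only new stereocentre, C1, is controlled by C10: C1 is held on the ring face opposite the C10–O bond, C5 bonds to it on that face, and the shift should turn (S)-C10 into (S)-C1 while C8 is untouched. The step needs 6-endo over 5-exo attack, secured by the terminal alkyne and the tertiary cation from the 1,1-disubstituted alkene, and migration of C5 over C9, secured by the higher migratory aptitude of an alkenyl carbon and by the bridgehead-alkene strain a C9 shift would create.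

**Step 8**
Reactants: 8 (1S,8S)-bicyclic dienone ketal
Product: 10 (1S,8S)-cross-conjugated dienone: C2=C3, C4 ketone, C5=C6, C7 ethylene ketal, 8-CH3, C10 ketone, via allylic hydroperoxide 9 (not isolated)
Conditions: O2, tetraphenylporphyrin (cat.), visible light, CH2Cl2, −20 °C; then Ac2O, pyridine, DMAP (cat.), 0 °C
Reagents that add atoms: dioxygen, O=O
Why: Schenck ene reaction of singlet oxygen then Kornblum–DeLaMare dehydration: only C2 offers transferable allylic hydrogens (C5 and C7 have none) and the diene is locked s-trans, so oxygen enters at C4 with shift of the alkene to C2=C3 and the secondary hydroperoxide is dehydrated to the C4 ketone.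

**Step 9**
Reactants: 10 (1S,8S)-cross-conjugated dienone
Product: 11 (1S,5R,8S)-trans-fused diketone: C4 and C10 ketones, C7 ethylene ketal, 8-CH3, H-5 anti to 1-CH3
Conditions: H2 (1 atm), Pd/C, EtOAc, rt
Reagents that add atoms: none
Why: Heterogeneous hydrogenation of both conjugated alkenes, with hydrogen delivered to C5 from the face opposite the angular methyl on the adjacent C1, which sets the trans ring fusion under neutral conditions that avoid epimerisation next to the C4 ketone.

**Step 10**
Reactants: 11 (1S,5R,8S)-trans-fused diketone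
Product: 12 (1S,4R,5R,8S)-4-hydroxy-4-isopropyl ketone: C10 ketone, C7 ethylene ketal, 8-CH3
Conditions: iPrMgCl, CeCl3, THF, −78 °C; aq NH4Cl
Reagents that add atoms: isopropylmagnesium chloride, CC(C)[Mg]Cl
Why: Organocerium addition to a ketone: the cyclopentanone C4 is far more accessible than the C10 ketone flanked by quaternary C1, and attack anti to the axial angular methyl (syn to H-5) should place isopropyl cis to H-5 and the hydroxyl cis to 1-CH3.

**Step 11**
Reactants: 12 (1S,4R,5R,8S)-4-hydroxy-4-isopropyl ketone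
Product: 14 (1S,4R,5R,8S)-C10 enol triflate (C9=C10), via dipotassium alkoxide enolate 13 (not isolated)
Conditions: KN(SiMe3)2 (2.2 equiv), THF, −78 °C; PhNTf2; aq NH4Cl
Reagents that add atoms: N-phenylbis(trifluoromethanesulfonimide), O=S(=O)(N(c1ccccc1)S(=O)(=O)C(F)(F)F)C(F)(F)F
Why: Enolate O-triflation: the C10 ketone can enolise only towards C9 because C1 is quaternary, and the tertiary alkoxide is too hindered to be sulfonylated.

**Step 12**
Reactants: 14 (1S,4R,5R,8S)-C10 enol triflate
Product: 15 (1R,4R,5R,8S)-C9=C10 alkene: C4 carbinol, C7 ethylene ketal, 8-CH3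
Conditions: Pd(OAc)2 (5 mol%), PPh3, HCO2H, Bu3N, DMF, 60 °C
Reagents that add atoms: none
Why: Palladium-catalysed formate reduction of a vinyl triflate (oxidative addition, formate exchange, decarboxylation, reductive elimination) removes the C10 oxygen and leaves the C9=C10 alkene.

**Step 13**
Reactants: 15 (1R,4R,5R,8S)-C9=C10 alkene
Product: 17 (1R,4R,5R)-conjugated enone: C7 ketone, C8(CH3)=C9, C10 CH2, via β,γ-unsaturated ketone 16 (not isolated)
Conditions: 2 M aq HCl, THF, rt; extractive work-up; DBU, CH2Cl2, rt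
Reagents that add atoms: water, O
Why: Acid hydrolysis of the dioxolane unveils the C7 ketone and base then moves the β,γ-alkene into conjugation through the dienolate, giving the more stable α-methyl enone and erasing the relay stereocentre C8.

**Step 14**
Reactants: 17 (1R,4R,5R)-conjugated enone
Product: 19 (1R,4R,5S,6R)-6-hydroxy enone, via dilithium alkoxide enolate 18 (not isolated)
Conditions: LiN(iPr)2 (2.2 equiv), THF, −78 °C; 2-(phenylsulfonyl)-3-phenyloxaziridine; aq NH4Cl
Reagents that add atoms: 2-(phenylsulfonyl)-3-phenyloxaziridine, O=S(=O)(c1ccccc1)N1OC1c1ccccc1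
Why: Kinetic α′-deprotonation of the enone at C6 and enolate oxidation with an N-sulfonyloxaziridine, where approach anti to the axial angular methyl should give the equatorial C6 hydroxyl cis to H-5, which is also the more stable epimer.

**Step 15**
Reactants: 19 (1R,4R,5S,6R)-6-hydroxy enone; 20 4-(benzyloxy)benzoic acid
Product: 21 (1R,4R,5S,6R)-6-[4-(benzyloxy)benzoyloxy] enone
Conditions: DCC, DMAP, CH2Cl2, rt
Reagents that add atoms: none
Why: Steglich esterification acylates the secondary C6 hydroxyl, while the tertiary C4 hydroxyl is too hindered to react.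

**Step 16**
Reactants: 21 (1R,4R,5S,6R)-6-[4-(benzyloxy)benzoyloxy] enone
Product: 22 (1R,4R,5S,6R,8S,9S)-8,9-diol (benzyl ether of the target)
Conditions: OsO4 (5 mol%), N-methylmorpholine N-oxide, acetone/H2O, rt
Reagents that add atoms: N-methylmorpholine N-oxide, C[N+]1([O-])CCOCC1; water, O; osmium tetroxide (catalytic oxygen carrier), O=[Os](=O)(=O)=O
Why: Catalytic syn-dihydroxylation of the only remaining alkene, with OsO4 expected to add from the face opposite the axial angular methyl at C1, which sets C8 and C9 together as the cis-diol on the face of H-5.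

**Step 17**
Reactants: 22 (1R,4R,5S,6R,8S,9S)-8,9-diol benzyl ether
Product: 23 target, (1R,4R,5S,6R,8S,9S)-4,8,9-trihydroxy-4-isopropyl-1,8-dimethyl-7-oxobicyclo[5.3.0]decan-6-yl 4-hydroxybenzoate (numbering as above)
Conditions: H2 (1 atm), Pd/C, EtOAc, rt
Reagents that add atoms: none
Why: Hydrogenolysis of the benzyl aryl ether under neutral conditions frees the phenol without touching the ester, the ketol or the tertiary alcohols.

**Compound list**

1 | 1,4-dioxaspiro[4.5]deca-6,9-dien-8-one (p-benzoquinone mono(ethylene ketal)) | O=C1C=CC2(OCCO2)C=C1 | starting material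
2 | (S)-10-methyl-1,4-dioxaspiro[4.5]dec-6-en-8-one | O=C1C=CC2(OCCO2)[C@@H](C)C1 | intermediate
3 | (S)-7-iodo-10-methyl-1,4-dioxaspiro[4.5]dec-6-en-8-one | O=C1C(I)=CC2(OCCO2)[C@@H](C)C1 | intermediate
4 | (S)-10-methyl-7-[(trimethylsilyl)ethynyl]-1,4-dioxaspiro[4.5]dec-6-en-8-one | O=C1C(C#C[Si](C)(C)C)=CC2(OCCO2)[C@@H](C)C1 | intermediate
5 | (8S,10S)-10-methyl-8-(prop-1-en-2-yl)-7-[(trimethylsilyl)ethynyl]-1,4-dioxaspiro[4.5]dec-6-en-8-ol | CC(=C)[C@]1(O)C(C#C[Si](C)(C)C)=CC2(OCCO2)[C@@H](C)C1 | intermediate
6 | (8S,10S)-7-ethynyl-10-methyl-8-(prop-1-en-2-yl)-1,4-dioxaspiro[4.5]dec-6-en-8-ol | CC(=C)[C@]1(O)C(C#C)=CC2(OCCO2)[C@@H](C)C1 | intermediate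
7 | triethylsilyl ether of 6, (8S,10S) | CC(=C)[C@]1(O[Si](CC)(CC)CC)C(C#C)=CC2(OCCO2)[C@@H](C)C1 | intermediate
8 | (1S,8S)-bicyclic dienone ketal (C3=C4, C5=C6, C7 ethylene ketal, C10 ketone, 1-CH3, 8-CH3) | C[C@]12CC=CC1=CC3(OCCO3)[C@@H](C)CC2=O | intermediate
9 | C4 hydroperoxide of the C2=C3, C5=C6 diene (both C4 epimers) | C[C@]12C=CC(OO)C1=CC3(OCCO3)[C@@H](C)CC2=O | intermediate (not isolated)
10 | (1S,8S)-cross-conjugated dienone (C2=C3, C4 ketone, C5=C6, C7 ketal, C10 ketone) | C[C@]12C=CC(=O)C1=CC3(OCCO3)[C@@H](C)CC2=O | intermediate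
11 | (1S,5R,8S)-trans-fused 4,10-diketone, C7 ethylene ketal | C[C@]12CCC(=O)[C@@H]1CC3(OCCO3)[C@@H](C)CC2=O | intermediate
12 | (1S,4R,5R,8S)-4-hydroxy-4-isopropyl-10-ketone, C7 ethylene ketal | CC(C)[C@]1(O)CC[C@]2(C)C(=O)C[C@H](C)C3(OCCO3)C[C@H]21 | intermediate
13 | dipotassium C4-alkoxide C9=C10 enolate of 12 | CC(C)[C@]1([O-])CC[C@]2(C)C([O-])=C[C@H](C)C3(OCCO3)C[C@H]21.[K+].[K+] | intermediate (not isolated)
14 | (1S,4R,5R,8S)-C10 enol triflate | CC(C)[C@]1(O)CC[C@]2(C)C(OS(=O)(=O)C(F)(F)F)=C[C@H](C)C3(OCCO3)C[C@H]21 | intermediate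
15 | (1R,4R,5R,8S)-C9=C10 alkene, C7 ethylene ketal | CC(C)[C@]1(O)CC[C@]2(C)C=C[C@H](C)C3(OCCO3)C[C@H]21 | intermediate
16 | (1R,4R,5R,8S)-β,γ-unsaturated ketone (C7 ketone, C9=C10) | CC(C)[C@]1(O)CC[C@]2(C)C=C[C@H](C)C(=O)C[C@H]21 | intermediate (not isolated)
17 | (1R,4R,5R)-conjugated enone (C7 ketone, C8(CH3)=C9) | CC(C)[C@]1(O)CC[C@]2(C)CC=C(C)C(=O)C[C@H]21 | intermediate
18 | dilithium C4-alkoxide C6=C7 enolate of 17 | CC(C)[C@]1([O-])CC[C@]2(C)CC=C(C)C([O-])=C[C@H]21.[Li+].[Li+] | intermediate (not isolated)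
19 | (1R,4R,5S,6R)-6-hydroxy enone | CC(C)[C@]1(O)CC[C@]2(C)CC=C(C)C(=O)[C@H](O)[C@H]21 | intermediate
20 | 4-(benzyloxy)benzoic acid | OC(=O)c1ccc(OCc2ccccc2)cc1 | starting material
21 | (1R,4R,5S,6R)-6-[4-(benzyloxy)benzoyloxy] enone | CC(C)[C@]1(O)CC[C@]2(C)CC=C(C)C(=O)[C@H](OC(=O)c3ccc(OCc4ccccc4)cc3)[C@H]21 | intermediate
22 | (1R,4R,5S,6R,8S,9S)-8,9-diol, benzyl ether of the target | CC(C)[C@]1(O)CC[C@]2(C)C[C@H](O)[C@](C)(O)C(=O)[C@H](OC(=O)c3ccc(OCc4ccccc4)cc3)[C@H]21 | intermediate
23 | target, (1R,4R,5S,6R,8S,9S) | CC(C)[C@]1(O)CC[C@]2(C)C[C@H](O)[C@](C)(O)C(=O)[C@H](OC(=O)c3ccc(O)cc3)[C@H]21 | target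

**Totals.** 17 steps; longest linear sequence 17 steps (from 1).

**Steps most likely to fail**

Step 7. The doubly allylic tertiary silyl ether may ionise before cyclisation, or the cyclised cation may collapse to a cyclopropyl gold carbene before the 1,2-shift. Fallback: trigger the same carbocyclisation/1,2-shift with an iodonium electrophile in place of the metal. Setting out from 7, N-iodosuccinimide and iPrOH in CH2Cl2 at −40 °C should give the 4-iodo analogue of 8, vinyl iodide F1. Miyaura borylation (PdCl2(dppf), B2pin2, KOAc, dioxane, 80 °C) would give the dienylboronate F2, and oxidation (NaBO3·4H2O, THF/H2O) the C4 enone F3. Hydrogenation (H2, Pd/C, EtOAc) then comes back to the route at 11, so step 8 is bypassed as well.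

Step 8. Oxygenation of the diene may be unselective or slow, and the cross-conjugated dienone may decompose during the elimination. Fallback: oxidise ring A stepwise. Setting out from 8, OsO4/N-methylmorpholine N-oxide should dihydroxylate the less hindered disubstituted C3=C4 to the 3,4-diol F4. MnO2 in CH2Cl2 would oxidise only the allylic C4 hydroxyl to the hydroxy enone F5, and hydrogenation (H2, Pd/C) would give the trans-fused hydroxy diketone F6. SmI2 in THF/MeOH at −78 °C removes the hydroxyl next to the ketone and comes back at 11.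

Step 14. Deprotonation may occur at C10 (γ) instead of C6, the C4 alkoxide may interfere, or oxygen transfer may lack facial selectivity. Fallback: radical α′-acetoxylation in place of enolate oxidation. Setting out from 17, Mn(OAc)3 in refluxing benzene should give the 6-acetoxy enone F7. K2CO3 in MeOH at 0 °C cleaves the acetate, lets C6 settle in the equatorial orientation and comes back at 19.

**Further compounds**

F1 | step 7 | (1S,8S)-4-iodo analogue of 8 | C[C@]12CC=C(I)C1=CC3(OCCO3)[C@@H](C)CC2=O
F2 | step 7 | (1S,8S)-4-(pinacolatoboryl) analogue of 8 | C[C@]12CC=C(B3OC(C)(C)C(C)(C)O3)C1=CC3(OCCO3)[C@@H](C)CC2=O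
F3 | step 7 | (1S,8S)-enone: C4 ketone conjugated to C5=C6, C7 ethylene ketal, C10 ketone | C[C@]12CCC(=O)C1=CC3(OCCO3)[C@@H](C)CC2=O
F4 | step 8 | (1S,8S)-3,4-diol of 8, C5=C6 retained (C3 and C4 configuration immaterial) | C[C@]12CC(O)C(O)C1=CC3(OCCO3)[C@@H](C)CC2=O
F5 | step 8 | (1S,8S)-3-hydroxy-4-oxo enone, C5=C6 | C[C@]12CC(O)C(=O)C1=CC3(OCCO3)[C@@H](C)CC2=O
F6 | step 8 | (1S,5R,8S)-trans-fused 3-hydroxy-4,10-diketone | C[C@]12CC(O)C(=O)[C@@H]1CC3(OCCO3)[C@@H](C)CC2=O
F7 | step 14 | (1R,4R,5S,6R)-6-acetoxy enone (acetate of 19) | CC(C)[C@]1(O)CC[C@]2(C)CC=C(C)C(=O)[C@H](OC(C)=O)[C@H]21
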